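C1 quaternary (C-methyl), C2, C3, C4 (isopropyl carbinol), C5 (ring-fusion CH), C6 (acyloxy CH), C7, C8 (carries formyl carbon C14), C9, C10; ring A = C1–C5, ring B = C1, C5–C10; the target is (1R,4R,5S,6S).
Cuts, in retrosynthetic order: the C6–O ester bond; C4–isopropyl (back to a C4 ketone); C5–H and C6–O (back to a C5=C6 alkene); C7–C8 and C1–C10 of ring B in one stroke; last the vinyl–ring bond C5–C6, back to 3-methylcyclopent-2-en-1-one.
Enabling feature: in ring B the formyl-bearing C8 of the C8=C9 alkene lies two bonds from quaternary C1 and one methylene (C7) from C6, so with C5=C6 drawn ring B is a cyclohepta-1,4-diene; C8–C9–C10 is a vinylcarbenoid and C7–C6–C5–C1 a 2-vinylcyclopentene.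
Forward order: ring A is bought as the cyclopentenone and becomes the ketal-masked vinyl diene; ring B is closed onto it by carbenoid cyclopropanation and Cope ring expansion; then C5/C6 are functionalised, C14 is reduced, C4 is unmasked and isopropylated, C14 is re-oxidised and O6 acylated.
Stereochemistry: C1 from the chiral dirhodium prolinate, relayed by the boat Cope shift; C5 and C6 from one syn hydroboration on the face away from the C1 methyl; C4 from α-face addition to the trans-fused ketone.

Key step: step 5

Assumption: prolinate dirhodium catalysts are taken to give, from a monosubstituted alkene and a donor/acceptor diazoacetate, the E-cyclopropane; relayed through the boat Cope shift the (1S,2S) sense of 8 would give (R)-C1, so the route is written for the enantiomer of Rh2(DOSP)4 that delivers (1S,2S)-8.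

Step 1
Reactants: 1 3-methylcyclopent-2-en-1-one
Product: 2 2-iodo-3-methylcyclopent-2-en-1-one
Conditions: I2, pyridine, CH2Cl2, 0 °C to rt
Reagents that add atoms: iodine, II
Why: Pyridine-mediated α-iodination of the enone (conjugate addition of pyridine, iodination of the enolate, elimination) puts the halogen on the carbon that becomes C5.

Step 2
Reactants: 2 2-iodo-3-methylcyclopent-2-en-1-one
Product: 3 6-iodo-7-methyl-1,4-dioxaspiro[4.4]non-6-ene
Conditions: ethylene glycol, p-TsOH·H2O (cat.), benzene, reflux, Dean–Stark trap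
Reagents that add atoms: ethylene glycol, OCCO
Why: Acid-catalysed ketalisation with azeotropic removal of water masks the future C4 ketone, and with the α-halogen in place the double bond does not migrate, as in the well-known 2-bromo analogue.

Step 3
Reactants: 3 6-iodo-7-methyl-1,4-dioxaspiro[4.4]non-6-ene; 4 tributyl(vinyl)stannane
Product: 5 7-methyl-6-vinyl-1,4-dioxaspiro[4.4]non-6-ene
Conditions: Pd(PPh3)4 (5 mol %), CuI (10 mol %), CsF, DMF, 45 °C
Reagents that add atoms: none
Why: Stille cross-coupling of the vinyl iodide with the vinylstannane, accelerated by CuI and fluoride for the hindered tetrasubstituted halide, gives the 1,3-diene with the ring alkene in place.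

Step 4
Reactants: 6 methyl but-3-enoate
Product: 7 methyl 2-diazobut-3-enoate
Conditions: 4-acetamidobenzenesulfonyl azide, DBU, MeCN, 0 °C; cold pentane extraction, used at once
Reagents that add atoms: 4-acetamidobenzenesulfonyl azide, CC(=O)Nc1ccc(cc1)S(=O)(=O)N=[N+]=[N-]
Why: Regitz diazo transfer to the methylene activated by both the ester and the vinyl group; the product is kept cold and used immediately because it closes slowly to a pyrazole at room temperature.

Step 5
Reactants: 5 7-methyl-6-vinyl-1,4-dioxaspiro[4.4]non-6-ene; 7 methyl 2-diazobut-3-enoate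
Product: 9 ketal diene ester [(1R); C4 ethylene ketal; C5=C6; C8=C9; CO2Me on C8], via cis-divinylcyclopropane 8 (not isolated)
Conditions: Rh2(DOSP)4 [dirhodium tetrakis(N-(4-dodecylbenzenesulfonyl)prolinate)] (1 mol %, enantiomer giving (1S,2S)-8), hexanes, −78 °C, 7 (about 2 equiv) added slowly, then rt; then toluene, 80 °C
Reagents that add atoms: none
Why: Loss of N2 from 7 at the dirhodium centre gives a donor/acceptor carbenoid whose carbon (C8) cyclopropanates the vinyl group C6=C7 by the usual asynchronous end-on approach, giving E-cyclopropane 8 with the C9=C10 vinyl and the cyclopentenyl group cis. The cis-divinylcyclopropane then undergoes a [3,3] shift through the enforced boat transition state, forming C1–C10 and breaking C6–C8, so seven-membered ring B closes by ring expansion of the three-membered ring, in sum a formal [4+3] cycloaddition of C7, C6, C5, C1 with C8, C9, C10. The closest known reaction is the tandem cyclopropanation/Cope rearrangement of vinyldiazoacetates with 1,3-dienes under chiral dirhodium carboxylates, including 1-vinylcycloalkenes whose substituted ring terminus becomes quaternary. C1, the only stereocentre formed, is controlled by the enantioface selection of the prolinate catalyst at the vinyl group and is transferred stereospecifically by the boat geometry to (R)-C1. The step needs site selectivity for the vinyl group over the ring alkene, the allylic C–H bonds and the ketal oxygens, which the substrate secures because the ring alkene is tetrasubstituted and the vinyl group is the only monosubstituted, electron-rich π bond. Because the ring methyl is cis to C6 and must pass over the cyclopropane in the boat, the mixture is warmed after carbene transfer to complete the shift.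

Step 6
Reactants: 9 ketal diene ester
Product: 11 (1R,5S,6S)-6-hydroxy ketal ester [5α-H; 6α-OH; C8=C9 retained], via C6 alkylborane 10 (not isolated)
Conditions: BH3·THF (1.5 equiv), THF, 0 °C to rt; then aq. NaOH, 30% H2O2, 0 °C
Reagents that add atoms: hydrogen peroxide, OO; borane–tetrahydrofuran complex, B.C1CCOC1 (boron of 10 only)
Why: Syn hydroboration of the electron-rich trisubstituted C5=C6 with boron on the less substituted C6 is expected on the α-face away from the C1 methyl, as with angularly methylated hydrindenes and Δ5-steroids, which sets H5 and O6 cis to each other and trans to the methyl (trans ring fusion), while the electron-poor enoate reacts more slowly and the oxidation proceeds with retention.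

Step 7
Reactants: 11 (1R,5S,6S)-6-hydroxy ketal ester
Product: 12 6-O-tert-butyldimethylsilyl ether of 11
Conditions: TBSOTf, 2,6-lutidine, CH2Cl2, −78 to 0 °C
Reagents that add atoms: tert-butyldimethylsilyl trifluoromethanesulfonate, CC(C)(C)[Si](C)(C)OS(=O)(=O)C(F)(F)F
Why: Silylation of the hindered secondary alcohol with the silyl triflate under lutidine buffering, which leaves the dioxolane intact, protects O6 through the hydride and organometallic steps.

Step 8
Reactants: 12 6-O-silyl ketal ester
Product: 13 C14 allylic alcohol [C4 ketal; 6-OTBS]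
Conditions: i-Bu2AlH (3 equiv), CH2Cl2, −78 to 0 °C; aq. potassium sodium tartrate
Reagents that add atoms: none
Why: i-Bu2AlH reduces the conjugated methyl ester by 1,2-addition to the primary allylic alcohol without touching the ketal, the silyl ether or the C8=C9 alkene.

Step 9
Reactants: 13 C14 allylic alcohol
Product: 14 (1R,5S,6S)-C4 ketone [6-OTBS; C14 OH]
Conditions: PPTS (cat.), acetone/H2O, 50 °C
Reagents that add atoms: water, O
Why: Mild acid-catalysed hydrolysis of the dioxolane frees the C4 ketone while the secondary silyl ether survives, weak acid being chosen because the β-silyloxy ketone would eliminate across C5–C6 under base.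

Step 10
Reactants: 14 C4 ketone
Product: 15 (1R,4R,5S,6S)-4-isopropyl-4,14-diol 6-O-silyl ether
Conditions: i-PrMgCl (4 equiv), CeCl3 (anhydrous, 4 equiv), THF, −78 to −40 °C; aq. NH4Cl
Reagents that add atoms: isopropylmagnesium chloride, CC(C)[Mg]Cl
Why: Organocerium 1,2-addition, in which the weakly basic i-PrCeCl2 adds to the enolisable β-silyloxy ketone without elimination or hydride transfer, should occur on the α-face anti to the adjacent C5–C6 bond and the angular methyl, giving the 4β-hydroxyl (4R) with the C14 hydroxyl carried as its cerium alkoxide.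

Step 11
Reactants: 15 4-isopropyl diol 6-O-silyl ether
Product: 16 (1R,4R,5S,6S)-4,6,14-triol
Conditions: TBAF, THF, rt
Reagents that add atoms: none
Why: Fluoride cleavage of the silyl ether, driven by Si–F bond formation, frees O6 at a stage where no base-sensitive carbonyl group is present.

Step 12
Reactants: 16 4,6,14-triol
Product: 17 (1R,4R,5S,6S)-4,6-dihydroxy C14 enal
Conditions: MnO2 (activated), CH2Cl2, rt
Reagents that add atoms: none
Why: MnO2 oxidises only the allylic primary alcohol to the conjugated aldehyde and leaves the saturated secondary and tertiary hydroxyls untouched.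

Step 13
Reactants: 18 4-hydroxybenzoic acid
Product: 20 4-[(tert-butyldimethylsilyl)oxy]benzoic acid, via bis-silylated benzoate 19 (not isolated)
Conditions: TBSCl (2.5 equiv), imidazole, DMF, rt; then AcOH, THF/H2O, rt
Reagents that add atoms: tert-butyldimethylsilyl chloride, CC(C)(C)[Si](C)(C)Cl
Why: Exhaustive silylation followed by selective hydrolysis of the labile silyl ester leaves the phenol masked and the carboxylic acid free for coupling.

Step 14
Reactants: 17 4,6-dihydroxy enal; 20 4-[(tert-butyldimethylsilyl)oxy]benzoic acid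
Product: 21 6-O-[4-(tert-butyldimethylsilyloxy)benzoyl] ester of 17
Conditions: EDC·HCl, DMAP, CH2Cl2, rt
Reagents that add atoms: none
Why: Steglich esterification (carbodiimide activation, acyl transfer by DMAP) acylates the secondary C6 hydroxyl with retention and leaves the tertiary C4 hydroxyl alone, as in known 6-O-acylations of daucane 4,6-diols.

Step 15
Reactants: 21 silyl-protected ester
Product: 22 target, (1R,4R,5S,6S)-6-O-(4-hydroxybenzoyl) enal
Conditions: TBAF (1.1 equiv), AcOH (1.2 equiv), THF, 0 °C
Reagents that add atoms: none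
Why: Buffered fluoride removes the aryl silyl ether within minutes at 0 °C without transesterifying the benzoate or isomerising the enal.

Compound list
1 | 3-methylcyclopent-2-en-1-one | CC1=CC(=O)CC1 | starting material
2 | 2-iodo-3-methylcyclopent-2-en-1-one | CC1=C(I)C(=O)CC1 | intermediate
3 | 6-iodo-7-methyl-1,4-dioxaspiro[4.4]non-6-ene | CC1=C(I)C2(CC1)OCCO2 | intermediate
4 | tributyl(vinyl)stannane | C=C[Sn](CCCC)(CCCC)CCCC | starting material
5 | 7-methyl-6-vinyl-1,4-dioxaspiro[4.4]non-6-ene | C=CC1=C(C)CCC12OCCO2 | intermediate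
6 | methyl but-3-enoate | C=CCC(=O)OC | starting material
7 | methyl 2-diazobut-3-enoate | COC(=O)C(=[N+]=[N-])C=C | intermediate
8 | methyl (1S,2S)-2-(7-methyl-1,4-dioxaspiro[4.4]non-6-en-6-yl)-1-vinylcyclopropane-1-carboxylate (vinyl cis to the cyclopentenyl group) | COC(=O)[C@]1(C=C)C[C@H]1C1=C(C)CCC12OCCO2 | intermediate (not isolated)
9 | ketal diene ester: (1R)-1-methyl, 4,4-ethylenedioxy, C5=C6 and C8=C9, CO2Me on C8 | COC(=O)C1=CC[C@@]2(C)CCC3(OCCO3)C2=CC1 | intermediate
10 | C6 alkylborane of 9 (5α-H, 6α-BH2) | COC(=O)C1=CC[C@@]2(C)CCC3(OCCO3)[C@@H]2[C@@H](B)C1 | intermediate (not isolated)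
11 | (1R,5S,6S)-6-hydroxy ketal ester (5α-H, 6α-OH, C8=C9, CO2Me on C8) | COC(=O)C1=CC[C@@]2(C)CCC3(OCCO3)[C@@H]2[C@@H](O)C1 | intermediate
12 | 6-O-tert-butyldimethylsilyl ether of 11 | COC(=O)C1=CC[C@@]2(C)CCC3(OCCO3)[C@@H]2[C@@H](O[Si](C)(C)C(C)(C)C)C1 | intermediate
13 | (1R,5S,6S)-C14 allylic alcohol, C4 ketal, 6-OTBS | OCC1=CC[C@@]2(C)CCC3(OCCO3)[C@@H]2[C@@H](O[Si](C)(C)C(C)(C)C)C1 | intermediate
14 | (1R,5S,6S)-C4 ketone, 6-OTBS, C14 OH | OCC1=CC[C@@]2(C)CCC(=O)[C@@H]2[C@@H](O[Si](C)(C)C(C)(C)C)C1 | intermediate
15 | (1R,4R,5S,6S)-4-isopropyl-4,14-diol, 6-OTBS | OCC1=CC[C@@]2(C)CC[C@@](O)(C(C)C)[C@@H]2[C@@H](O[Si](C)(C)C(C)(C)C)C1 | intermediate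
16 | (1R,4R,5S,6S)-4-isopropyl-4,6,14-triol | OCC1=CC[C@@]2(C)CC[C@@](O)(C(C)C)[C@@H]2[C@@H](O)C1 | intermediate
17 | (1R,4R,5S,6S)-4,6-dihydroxy-4-isopropyl C14 enal | O=CC1=CC[C@@]2(C)CC[C@@](O)(C(C)C)[C@@H]2[C@@H](O)C1 | intermediate
18 | 4-hydroxybenzoic acid | O=C(O)c1ccc(O)cc1 | starting material
19 | tert-butyldimethylsilyl 4-[(tert-butyldimethylsilyl)oxy]benzoate | CC(C)(C)[Si](C)(C)OC(=O)c1ccc(O[Si](C)(C)C(C)(C)C)cc1 | intermediate (not isolated)
20 | 4-[(tert-butyldimethylsilyl)oxy]benzoic acid | CC(C)(C)[Si](C)(C)Oc1ccc(cc1)C(=O)O | intermediate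
21 | 6-O-[4-(tert-butyldimethylsilyloxy)benzoyl] ester of 17 | O=CC1=CC[C@@]2(C)CC[C@@](O)(C(C)C)[C@@H]2[C@@H](OC(=O)c3ccc(O[Si](C)(C)C(C)(C)C)cc3)C1 | intermediate
22 | CNP0267880.1, (3R,3aS,4S,8aR)-6-formyl-3-hydroxy-8a-methyl-3-(propan-2-yl)-1,2,3,3a,4,5,8,8a-octahydroazulen-4-yl 4-hydroxybenzoate | CC(C)[C@]1(O)CC[C@]2(C)CC=C(C=O)C[C@H](OC(=O)c3ccc(O)cc3)[C@H]21 | target

Total step count: 15. Longest linear sequence: 13 steps (1, 2, 3, 5, 6, 7, 8, 9, 10, 11, 12, 14, 15); steps 4 and 13 are side branches.

Steps most likely to fail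

Step 6. The borane may be delivered to the β-face of C5=C6, because ring B folds C10 and C8 beneath the α-face while only the methyl guards the β-face; it may also attack the enoate. The fallback closes the β-face with a second group and sets out from 9. The ketal is hydrolysed (PPTS, acetone/H2O) to the enone F6. Corey–Bakshi–Shibata reduction with the (R)-oxazaborolidine and catecholborane, the alkenyl branch acting as the large group, should give the (4S)-allylic alcohol F7 (4β-OH), which is silylated (Et3SiCl, imidazole) to the triethylsilyl ether F8. Hydroboration then meets a β-face blocked by both the methyl and the adjacent silyloxy group and should give, through the alkylborane F9, the 5α-H, 6α-hydroxy compound F10. TBSOTf/2,6-lutidine gives the bis-silyl ether F11, PPTS in MeOH removes only the triethylsilyl group to give the C4 alcohol F12, and Dess–Martin oxidation gives the keto ester F13. i-PrMgCl/CeCl3 at −78 °C adds to the ketone in the presence of the conjugated ester to give the tertiary alcohol ester F14, and i-Bu2AlH reduction rejoins the route at 15.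

Step 5. The unsubstituted diazo ester may be lost by electrocyclisation to a pyrazole before carbene transfer, the carbenoid may be captured by a ketal oxygen, and enantioface selection may erode; a sluggish boat shift is met by heating. The fallback uses a stabilised, storable carbenoid precursor and sets out from 5. Methyl acetoacetate is converted by diazo transfer into methyl 2-diazo-3-oxobutanoate F1 and by TBSOTf/Et3N into methyl 3-[(tert-butyldimethylsilyl)oxy]-2-diazobut-3-enoate F2. With 5 and Rh2(PTAD)4 (dirhodium tetrakis[2-(adamantan-1-yl)-2-(1,3-dioxoisoindolin-2-yl)acetate], of the hand that induces in the required sense) in hexanes this should give, through the siloxy divinylcyclopropane F3, the 9-silyloxy cycloadduct F4. CsF/PhNTf2 converts the silyl enol ether directly into the enol triflate F5, and Pd(OAc)2/PPh3 with HCO2H/Et3N reduces the triflate to give 9.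

Step 10. Hydride transfer from the isopropyl reagent may reduce the hindered ketone, or enolisation may lead to loss of silanol across C5–C6. The fallback sets out from 14 and uses an sp2 nucleophile that cannot act as a hydride donor. Isopropenylmagnesium bromide/CeCl3 in THF at −78 °C should give the isopropenyl carbinol F15 by the same α-face addition. Hydrogenation over RhCl(PPh3)3 (H2, 1 atm, benzene) saturates the 1,1-disubstituted alkene in preference to the trisubstituted C8=C9 and returns 15.

Further compounds
F1 | step 5 | methyl 2-diazo-3-oxobutanoate | COC(=O)C(=[N+]=[N-])C(C)=O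
F2 | step 5 | methyl 3-[(tert-butyldimethylsilyl)oxy]-2-diazobut-3-enoate | COC(=O)C(=[N+]=[N-])C(=C)O[Si](C)(C)C(C)(C)C
F3 | step 5 | siloxy analogue of 8, silyloxyvinyl cis to the cyclopentenyl group (not isolated) | COC(=O)[C@]1(C(=C)O[Si](C)(C)C(C)(C)C)C[C@H]1C1=C(C)CCC12OCCO2
F4 | step 5 | 9-(tert-butyldimethylsilyloxy) analogue of 9 | COC(=O)C1=C(O[Si](C)(C)C(C)(C)C)C[C@@]2(C)CCC3(OCCO3)C2=CC1
F5 | step 5 | 9-(trifluoromethanesulfonyloxy) analogue of 9 | COC(=O)C1=C(OS(=O)(=O)C(F)(F)F)C[C@@]2(C)CCC3(OCCO3)C2=CC1
F6 | step 6 | (1R)-C4 enone, C5=C6 and C8=C9, CO2Me on C8 | COC(=O)C1=CC[C@@]2(C)CCC(=O)C2=CC1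
F7 | step 6 | (1R,4S)-4β-hydroxy diene ester | COC(=O)C1=CC[C@@]2(C)CC[C@H](O)C2=CC1
F8 | step 6 | 4-O-triethylsilyl ether of F7 | COC(=O)C1=CC[C@@]2(C)CC[C@H](O[Si](CC)(CC)CC)C2=CC1
F9 | step 6 | C6 alkylborane of F8 (5α-H, 6α-BH2; not isolated) | COC(=O)C1=CC[C@@]2(C)CC[C@H](O[Si](CC)(CC)CC)[C@@H]2[C@@H](B)C1
F10 | step 6 | 4β-triethylsilyloxy 6α-hydroxy ester (5α-H) | COC(=O)C1=CC[C@@]2(C)CC[C@H](O[Si](CC)(CC)CC)[C@@H]2[C@@H](O)C1
F11 | step 6 | 4β-triethylsilyloxy 6α-tert-butyldimethylsilyloxy ester | COC(=O)C1=CC[C@@]2(C)CC[C@H](O[Si](CC)(CC)CC)[C@@H]2[C@@H](O[Si](C)(C)C(C)(C)C)C1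
F12 | step 6 | 4β-hydroxy 6α-tert-butyldimethylsilyloxy ester | COC(=O)C1=CC[C@@]2(C)CC[C@H](O)[C@@H]2[C@@H](O[Si](C)(C)C(C)(C)C)C1
F13 | step 6 | C4 keto ester, 6-OTBS (methyl ester analogue of 14) | COC(=O)C1=CC[C@@]2(C)CCC(=O)[C@@H]2[C@@H](O[Si](C)(C)C(C)(C)C)C1
F14 | step 6 | 4β-hydroxy-4-isopropyl ester, 6-OTBS (methyl ester analogue of 15) | COC(=O)C1=CC[C@@]2(C)CC[C@@](O)(C(C)C)[C@@H]2[C@@H](O[Si](C)(C)C(C)(C)C)C1
F15 | step 10 | 4-isopropenyl analogue of 15 | OCC1=CC[C@@]2(C)CC[C@@](O)(C(C)=C)[C@@H]2[C@@H](O[Si](C)(C)C(C)(C)C)C1
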